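I will judge these set-ups by one concentration, so the first task is to find it.

| flask | starting material | reagent | free catalyst | remark | time |
|---|---|---|---|---|---|
| Saturday's | 0.25 M | 0.625 M | 1.2 mM | a single well-mixed tank run continuously and read at steady state, 250 s in it on average |  |
| Sunday's | 0.25 M | 0.625 M | 1.2 mM | everything together in a closed stirred flask, run for 50 s | 50 s |
| Tuesday's | 0.25 M | 0.625 M | 1.2 mM | one stirred flow tank at steady state, fed with the mixture as stated, mean residence time 50 s |  |
| Thursday's | 0.25 M | 0.625 M | 1.2 mM | a tube with plug flow, the mixed feed as stated, residence time 50 s | 50 s |

    reagent + free catalyst → catalyst intermediate A (k1 = 19.1 L mol⁻¹ s⁻¹)
    catalyst intermediate A ⇌ released group + catalyst intermediate B (K2 = 0.23 M, k2 = 13.6 s⁻¹)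
    catalyst intermediate B → catalyst intermediate C (k3 = 12.1 s⁻¹)
    starting material + catalyst intermediate C → catalyst intermediate D (k4 = 22.8 L mol⁻¹ s⁻¹)
    catalyst intermediate D → free catalyst + product (k5 = 8.72 s⁻¹)

* the set-up with the highest amount of product at the outlet or at the end, in percent of the starting material put in ("none" if the first two lie within 2 percentage points) (Saturday's / Sunday's / Tuesday's / Thursday's / none)
* amount of product at the outlet or at the end, in percent of the starting material put in, Saturday's
* amount of product at the outlet or at the end, in percent of the starting material put in, Sunday's
* amount of product at the outlet or at the end, in percent of the starting material put in, Tuesday's
* amount of product at the outlet or at the end, in percent of the starting material put in, Thursday's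

- the stated concentrations are those of everything mixed, before any reaction; amounts are the same in each set-up
- run time (Sunday's): 50 s

*What does the catalyst do?* It goes round a ring. Free catalyst takes up reagent and becomes catalyst intermediate A, which sheds released group to give B. B turns into C, C takes up starting material to give D, and D gives up product and returns free catalyst. The speed of product formation is therefore the catalyst charge divided by the time of one lap.

*How long is a lap at the charge?* Leaving out the way back, 4 of the waits do not depend on starting material. These are the wait for reagent and the waits in A, B and D, which sum to 0.355 s. The remaining wait, in C for starting material, is 0.175 s at the charge.

*Which concentration sets the order of the rate?* It is the crossover concentration, the [starting material] at which the wait in C equals the sum of the other waits, here 0.124 M. Far above it the rate is nearly zero order in [starting material], and far below it the rate is pseudo-first-order. The charge of 0.25 M is twice this value, so the run starts between the two.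

*Where is that weak?* It ignores the way back. At 0.205 M of released group, which is less than the charge of starting material, catalyst intermediate B returns to A as often as it moves on. Released group and falling reagent lengthen the other waits, so the crossover value belongs to the start and moves lower during a run.

*What do you commit to?* The starting speed is 2.26 mM s⁻¹. Held for Sunday's 50 s, it gives 45.2%, and I expect less than that as the lap lengthens. Thursday's tube has the same time and should match Sunday's flask. Tuesday's tank works at its outlet concentrations, so I put it lower. Over Saturday's 250 s, the starting speed gives 226%, more than the charge, so I expect that tank to run well down in [starting material].

The forecast gives 82.1% for Saturday's, 39.4% for Sunday's, 35.5% for Tuesday's and 39.4% for Thursday's, with Saturday's best. Its maker “applied that one rate law to each vessel”. My figure for Sunday's is higher than its number, being a starting-speed figure.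

The simulation gives 82.2% in Saturday's tank, 39.6% in Sunday's flask, 35.5% in Tuesday's tank and 39.6% in Thursday's tube, so Saturday's is best, as forecast. Tuesday's tank holds 0.161 M of starting material, more than the crossover concentration reckoned at the charge, while Saturday's tank holds 0.0444 M, about a third of that value, and in Saturday's tank the wait in C is 0.988 s, longer than the other waits reckoned at the charge. Run at 10 times its residence time, Tuesday's tank gives 91.7%.

The rate constants are made up; no experiment stands behind them.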